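## The problem

Target 18 is a (2S)-flavanone: a 4-hydroxy-3-methoxyphenyl ring B sits on C2 of a dihydropyranone ring C, which is fused through C4a–C8a to a phloroglucinol ring A. Flavanone numbering (O1, C2, C3, C4, C4a, C5–C8, C8a) is used throughout, also for the monocyclic ring C intermediates.

Ring A is fully differentiated. C5 carries a hydroxyl hydrogen-bonded to the C4 carbonyl, C6 a quaternary 1,1-dimethylallyl carbon wedged between two oxygens, C7 a free hydroxyl and C8 a hydrogen. Substitution or Claisen chemistry on an intact 5,7-dihydroxyflavanone distinguishes C6 from C8 poorly, and a tert-alkyl group cannot be put in by direct alkylation, so this pattern has to be built into the ring.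

C2 is the only stereocentre and nothing in the molecule can relay to it, so it must be set by a catalyst or reagent. It is also fragile. O1 is a β-leaving group relative to the C4 carbonyl, so base opens the ring to the chalcone. C2 is a para-oxygenated benzylic position, so strong acid can ionise the C2–O1 bond.

The 1,1-dimethylallyl group next to a phenol cyclises to a dihydrobenzofuran under strong acid, and three free phenols rule out oxidants and strong base late in the route.

The feature that opens a way is that C4a and C8a are the two sp2 carbons of a vinylogous ester in ring C. The other four ring A atoms read OH (C5), alkyl (C6), O (C7), H (C8), which is the pattern a vinylketene and a siloxyalkyne deliver in a benzannulation. The C5 hydroxyl arises free and the C7 oxygen arises silylated.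

## Retrosynthesis

**18 from 17.** Only two O–Si bonds are cut; the skeleton and C2 are already in place in 17. The C7 silyl ether is an unavoidable product of the ring-forming step, so the C4' phenol is given the same triisopropylsilyl group and both fall in one fluoride treatment. The C5 hydroxyl needs no protection because it emerges chelated to C4=O. The forward step must be non-basic so that the flavanone does not open to the chalcone.

**17 from 9 and 12.** Four bonds are cut: C8–C8a, C5–C6, C7–C8 and C4a–C5. This removes ring A entirely and leaves diazoketone 9, a monocyclic ring C that already holds C2, and the seven-carbon siloxyalkyne 12. The neighbouring cuts are weaker: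
- Cutting the C6–quaternary carbon bond on a finished ring A meets the C6/C8 ambiguity.
- Cutting ring C (chalcone route) forms C2 under equilibrating conditions.

The chosen cut instead forms ring A last, under neutral conditions, from a ring C whose stereocentre lies outside the reacting π system. The forward reaction passes through vinylketene 13, cyclobutenone 14, dienylketene 15 and dienone 16. It asks for one regiochemical event: the alkyne carbon bearing the tert-alkyl group must bond to the ketene carbonyl carbon.

**9 from 6 via 7 and 8.** The bond between the side-chain carbonyl carbon and the diazo carbon is cut, leading back through acid chloride 8 and acid 7 to methyl ester 6. This is the first half of an Arndt–Eistert sequence and adds the one carbon that becomes C8. The forward steps must free the acid without base, and must acylate the diazoalkane faster than it adds to the C4a=C8a bond.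

**6 from 2 and 4.** The O1–C8a and C2–C3 bonds are cut, a hetero-Diels–Alder disconnection that runs forward as a Mukaiyama aldol (adduct 5) followed by cyclocondensation. It is preferred over an oxa-Michael closure of an open-chain enone, because C2 is then set irreversibly by catalyst-controlled addition to an aldehyde and the C2–O bond is never broken afterwards. Aldehyde 2 is silylated vanillin 1. Diene 4 is the bis(silyl enol ether) of commercial diketo ester 3, whose ester carbon becomes the side-chain carbonyl of 9.

**12 from 10 via 11.** The alkyne is traced to ynolate 11 and on to ester 10 by a Kowalski one-carbon homologation. The quaternary carbon with its vinyl and two methyl groups is bought ready-made in 10, so the hardest carbon of ring A is never constructed on the ring.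

## Roads not taken

**Alternative 1: ortho-quinone methide cascade to the quaternary carbon.**
- **Cut:** the methyl and vinyl bonds to the quaternary carbon on a preformed phloroglucinol.
- **Forward key step:** a methyl Grignard reagent adds to the acetyl group of aryl ketone A1. The neighbouring Boc group migrates to the new alkoxide and leaves, giving an ortho-quinone methide. A vinyl Grignard reagent then adds 1,4 to give phenol A2.
- **Merits:** the most hindered carbon is made by two fast organomagnesium additions in one pot. Its position relative to the three oxygens is fixed by the starting ketone, and the three oxygens come out differentiated.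
- **Weak points:**
  - No ring and no stereocentre is formed.
  - From A2 the route still needs C-acylation of a crowded ring, a chalcone, and an enantioselective oxa-Michael closure that is reversible for such chalcones.
  - It carries four phenol protecting groups, one of them an acetal that must be removed by acid next to the acid-sensitive dimethylallyl/phenol pair.
  - A quinone methide with two methyl groups on the exocyclic carbon may tautomerise to an isopropenylphenol before the second nucleophile arrives.
- **Comparison:** this road is better at the quaternary carbon, where the chosen plan gambles on a hindered alkyne in step 7. Against that, the chosen plan sets C2 on a simple aldehyde and then places every ring A substituent in one neutral operation, in fewer steps.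

**Alternative 2: aryne annulation closing ring C.**
- **Cut:** O1–C8a and C4–C4a.
- **Forward key step:** fluoride unmasks the aryne from silyl triflate A3. The alkoxide of hydroxy ester A4 adds at C8a, the position remote from the C5 alkoxy group, and the C4a aryl anion closes onto the ester to give flavanone A5.
- **Merits:** ring C closes in one step. C2 is imported from A4, which is available by asymmetric hydrogenation of a β-keto ester; this is arguably a more dependable source of chirality than step 3 of the chosen route. The regiochemistry is electronically favoured.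
- **Weak points:**
  - A3 is a hexasubstituted benzene that already contains the quaternary carbon between two protected oxygens, so the ring A problem is only moved upstream.
  - The alkoxide of a β-hydroxy ester under fluoride can undergo retro-aldol cleavage or dehydration to the cinnamate.
  - Protonation of the aryl anion competes with acylation.
  - Three acetal groups must be removed by acid at the end, near the dimethylallyl/phenol pair and C2.
- **Comparison:** the stereocentre is better sourced here. The chosen plan answers with a much shorter path to ring A, because the quaternary carbon arrives in an acyclic ester, and pays for it with an untested cycloaddition.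

**Alternative 3: biomimetic Claisen annulation onto a chiral pyranone.**
- **Cut:** C8–C8a and C4a–C5.
- **Forward key step:** the terminal carbanion of the dianion of keto ester A7 displaces the methylthio group of pyranone A6 by addition–elimination at C8a. The extended enolate then attacks the ester, giving flavanone A8 with both ring A hydroxyls free.
- **Merits:** it uses the same chiral pyranone platform as the chosen plan, with no ring A protecting groups, no diazo compound and no photochemistry. It is the shortest route on paper.
- **Weak points:**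
  - The dianion is strongly basic, and in A6 the C3 hydrogens are acidic and O1 is set up for β-elimination, the one condition C2 does not tolerate.
  - The ester carbonyl of A7 is flanked by the tert-alkyl-bearing carbon, so the ring-closing acylation is hindered.
  - A7 itself requires tert-alkylation of an acetoacetate.
- **Comparison:** this road wins on step count and protecting-group economy. The chosen plan forms the same two bonds plus two more, and sets against it that ring A closes with no base present and C2 insulated.

Key step: step 7

Assumption: the (S)-disulfonimide of step 3 is taken to expose the Si face of aldehyde 2 to the enol silane, which gives 2S; if a pilot run shows the opposite sense, the (R)-catalyst is used and nothing else changes.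

## Route

Step 1
Reactants: 1 vanillin
Product: 2 3-methoxy-4-(triisopropylsilyloxy)benzaldehyde
Conditions: TIPSCl, imidazole, DMF, 25 °C
Reagents that add atoms: triisopropylsilyl chloride, CC(C)[Si](Cl)(C(C)C)C(C)C
Why: Standard phenol silylation; the bulky silyl ether is chosen to survive steps 3 to 7 and to leave together with the C7 silyl ether in step 8.

Step 2
Reactants: 3 methyl 2,4-dioxopentanoate
Product: 4 methyl (2Z)-2,4-bis(trimethylsilyloxy)penta-2,4-dienoate
Conditions: TMSOTf (2.3 equiv), Et3N, Et2O, 0 → 25 °C
Reagents that add atoms: trimethylsilyl trifluoromethanesulfonate, C[Si](C)(C)OS(=O)(=O)C(F)(F)F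
Why: Double O-silylation by soft enolisation, as used for 1,3-bis(silyloxy)dienes of 1,3-dicarbonyl compounds; the chelated enol is silylated first and the methyl ketone, the only remaining enolisable site, second, which should carry the enol geometry into the 2Z diene.

Step 3
Reactants: 2 3-methoxy-4-(triisopropylsilyloxy)benzaldehyde; 4 methyl (2Z)-2,4-bis(trimethylsilyloxy)penta-2,4-dienoate
Product: 6 methyl (2S)-2-[3-methoxy-4-(triisopropylsilyloxy)phenyl]-4-oxo-3,4-dihydro-2H-pyran-6-carboxylate, via silylated aldol adduct 5 (not isolated)
Conditions: (S)-3,3'-bis[3,5-bis(trifluoromethyl)phenyl]-1,1'-binaphthyl-2,2'-disulfonimide (5 mol%), Et2O, –78 → –20 °C; then TFA (cat.), CH2Cl2, 0 °C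
Reagents that add atoms: none
Why: Catalytic asymmetric hetero-Diels–Alder reaction run as a Mukaiyama aldol and cyclocondensation: the silylated disulfonimide activates 2 and the terminal enol silane carbon of 4 should add to the Si face, setting C2 as S under catalyst control. Brief acid then lets the C2 oxygen close onto the keto ester carbonyl and dehydrate, so the C2–O bond is never broken; aromatic aldehydes with 1,3-bis(silyloxy)dienes are an established substrate class and the ester on the diene is the only new element.

Step 4
Reactants: 6 methyl (2S)-2-[3-methoxy-4-(triisopropylsilyloxy)phenyl]-4-oxo-3,4-dihydro-2H-pyran-6-carboxylate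
Product: 7 (2S)-2-[3-methoxy-4-(triisopropylsilyloxy)phenyl]-4-oxo-3,4-dihydro-2H-pyran-6-carboxylic acid
Conditions: Me3SnOH (4 equiv), ClCH2CH2Cl, 70 °C; then cold 0.1 M aq. HCl wash
Reagents that add atoms: trimethyltin hydroxide, C[Sn](C)(C)O
Why: Tin hydroxide ester hydrolysis under near-neutral conditions; the activated alkoxyacrylate-type methyl ester should be cleaved without forming the C3 enolate that would expel O1 (retro-oxa-Michael), and the aryl silyl ether should survive.

Step 5
Reactants: 7 (2S)-2-[3-methoxy-4-(triisopropylsilyloxy)phenyl]-4-oxo-3,4-dihydro-2H-pyran-6-carboxylic acid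
Product: 9 (2S)-6-(diazoacetyl)-2-[3-methoxy-4-(triisopropylsilyloxy)phenyl]-2,3-dihydro-4H-pyran-4-one, via acid chloride 8 (not isolated)
Conditions: 1-chloro-N,N,2-trimethylprop-1-en-1-amine, CH2Cl2, 0 °C; then CH2N2 (1.5 equiv), Et3N, Et2O, –20 → 0 °C
Reagents that add atoms: diazomethane, C=[N+]=[N-]
Why: Acylation of diazomethane by an acid chloride (first stage of the Arndt–Eistert sequence) with an amine as HCl scavenger, which is permissible because 8 has no α-hydrogen. The chloro-enamine forms 8 without free HCl, and a small excess of diazomethane at low temperature should limit dipolar cycloaddition to the push-pull C4a=C8a bond.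

Step 6
Reactants: 10 methyl 2,2-dimethylbut-3-enoate
Product: 12 3,3-dimethyl-1-(triisopropylsilyloxy)pent-4-en-1-yne, via lithium ynolate 11 (not isolated)
Conditions: CH2Br2, LiTMP, THF, –78 °C; then n-BuLi, –78 → 25 °C; then TIPSCl, 0 → 25 °C
Reagents that add atoms: dibromomethane, BrCBr; triisopropylsilyl chloride, CC(C)[Si](Cl)(C(C)C)C(C)C
Why: Kowalski ester homologation stopped at the ynolate: LiCHBr2 adds to the ester, bromine–lithium exchange and 1,2-shift give ynolate 11, and the bulky silyl chloride silylates it on oxygen. The ester is non-enolisable and the vinyl group is inert to the bases used.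

Step 7
Reactants: 9 (2S)-6-(diazoacetyl)-2-[3-methoxy-4-(triisopropylsilyloxy)phenyl]-2,3-dihydro-4H-pyran-4-one; 12 3,3-dimethyl-1-(triisopropylsilyloxy)pent-4-en-1-yne
Product: 17 (2S)-5-hydroxy-2-[3-methoxy-4-(triisopropylsilyloxy)phenyl]-6-(2-methylbut-3-en-2-yl)-7-(triisopropylsilyloxy)-2,3-dihydro-4H-chromen-4-one, via vinylketene 13 (not isolated), via cyclobutenone 14 (not isolated), via dienylketene 15 (not isolated), via dienone 16 (not isolated)
Conditions: 12 (2 equiv), hν (254 nm, quartz), ClCH2CH2Cl, 25 °C; then 80 °C
Reagents that add atoms: none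
Why: Light expels N2 from 9 and Wolff migration of the pyranyl sp2 carbon gives vinylketene 13, forming C8–C8a. The electron-rich alkyne 12 traps the ketene in a [2+2] cycloaddition to cyclobutenone 14, forming C5–C6 and C7–C8. 4π-Electrocyclic opening of 14 gives dienylketene 15, and its 6π-electrocyclic closure onto C4a forms C4a–C5 and ring A as dienone 16, which enolises to the chelated C5 phenol 17. The closest known reaction is the second-generation Danheiser benzannulation of α,β-unsaturated diazoketones with siloxyalkynes to resorcinol monosilyl ethers; the pyranone-derived ketene and the tert-alkyl alkyne are new substrates within that class. No lasting stereocentre is made: the centres at the ring carbon of 14 and at C4a of 16 disappear on opening and aromatisation, and C2 lies outside the reacting π system with no acid or base present. The step needs regioselectivity in the [2+2]: the alkyne carbon remote from oxygen, which bears the tert-alkyl group, is the nucleophilic terminus of the ynol ether and should bond to the electrophilic ketene carbonyl carbon, placing the 1,1-dimethylallyl group at C6 between the two oxygens. It also needs chemoselectivity, which the large reactivity gap between the ynol ether and the isolated vinyl group of 12 should secure. Excess 12 and the low stationary ketene concentration under photolysis are meant to offset the slower addition of the hindered alkyne, and heating completes the conversion of 14.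

Step 8
Reactants: 17 (2S)-5-hydroxy-2-[3-methoxy-4-(triisopropylsilyloxy)phenyl]-6-(2-methylbut-3-en-2-yl)-7-(triisopropylsilyloxy)-2,3-dihydro-4H-chromen-4-one
Product: 18 (2S)-5,7-dihydroxy-2-(4-hydroxy-3-methoxyphenyl)-6-(2-methylbut-3-en-2-yl)-2,3-dihydro-4H-chromen-4-one
Conditions: HF·pyridine, pyridine, THF, 0 → 25 °C
Reagents that add atoms: none
Why: Fluoride cleavage of two aryl silyl ethers; the C7 ether, para to the C4 carbonyl, should go first and the guaiacyl ether more slowly. The pyridine-buffered, non-basic medium keeps phenoxide concentration low, so the flavanone should not open to the chalcone and C2 is retained; the alkene and the chelated C5 hydroxyl are not affected.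

## Compound list

1 | vanillin | COc1cc(C=O)ccc1O | starting material
2 | 3-methoxy-4-(triisopropylsilyloxy)benzaldehyde | COc1cc(C=O)ccc1O[Si](C(C)C)(C(C)C)C(C)C | intermediate
3 | methyl 2,4-dioxopentanoate | COC(=O)C(=O)CC(C)=O | starting material
4 | methyl (2Z)-2,4-bis(trimethylsilyloxy)penta-2,4-dienoate | COC(=O)/C(O[Si](C)(C)C)=C/C(=C)O[Si](C)(C)C | intermediate
5 | methyl (2Z,6S)-6-[3-methoxy-4-(triisopropylsilyloxy)phenyl]-4-oxo-2,6-bis(trimethylsilyloxy)hex-2-enoate | COC(=O)/C(O[Si](C)(C)C)=C/C(=O)C[C@H](O[Si](C)(C)C)c1ccc(O[Si](C(C)C)(C(C)C)C(C)C)c(OC)c1 | intermediate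
6 | methyl (2S)-2-[3-methoxy-4-(triisopropylsilyloxy)phenyl]-4-oxo-3,4-dihydro-2H-pyran-6-carboxylate | COC(=O)C1=CC(=O)C[C@@H](c2ccc(O[Si](C(C)C)(C(C)C)C(C)C)c(OC)c2)O1 | intermediate
7 | (2S)-2-[3-methoxy-4-(triisopropylsilyloxy)phenyl]-4-oxo-3,4-dihydro-2H-pyran-6-carboxylic acid | OC(=O)C1=CC(=O)C[C@@H](c2ccc(O[Si](C(C)C)(C(C)C)C(C)C)c(OC)c2)O1 | intermediate
8 | (2S)-2-[3-methoxy-4-(triisopropylsilyloxy)phenyl]-4-oxo-3,4-dihydro-2H-pyran-6-carbonyl chloride | ClC(=O)C1=CC(=O)C[C@@H](c2ccc(O[Si](C(C)C)(C(C)C)C(C)C)c(OC)c2)O1 | intermediate
9 | (2S)-6-(diazoacetyl)-2-[3-methoxy-4-(triisopropylsilyloxy)phenyl]-2,3-dihydro-4H-pyran-4-one | [N-]=[N+]=CC(=O)C1=CC(=O)C[C@@H](c2ccc(O[Si](C(C)C)(C(C)C)C(C)C)c(OC)c2)O1 | intermediate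
10 | methyl 2,2-dimethylbut-3-enoate | COC(=O)C(C)(C)C=C | starting material
11 | lithium 3,3-dimethylpent-4-en-1-yn-1-olate | C=CC(C)(C)C#C[O-].[Li+] | intermediate
12 | 3,3-dimethyl-1-(triisopropylsilyloxy)pent-4-en-1-yne | C=CC(C)(C)C#CO[Si](C(C)C)(C(C)C)C(C)C | intermediate
13 | (2S)-2-[3-methoxy-4-(triisopropylsilyloxy)phenyl]-6-(2-oxoethenyl)-2,3-dihydro-4H-pyran-4-one | O=C=CC1=CC(=O)C[C@@H](c2ccc(O[Si](C(C)C)(C(C)C)C(C)C)c(OC)c2)O1 | intermediate
14 | 4-{(2S)-2-[3-methoxy-4-(triisopropylsilyloxy)phenyl]-4-oxo-3,4-dihydro-2H-pyran-6-yl}-2-(2-methylbut-3-en-2-yl)-3-(triisopropylsilyloxy)cyclobut-2-en-1-one (either configuration at the cyclobutenone carbon bearing the pyranyl group) | C=CC(C)(C)C1=C(O[Si](C(C)C)(C(C)C)C(C)C)C(C2=CC(=O)C[C@@H](c3ccc(O[Si](C(C)C)(C(C)C)C(C)C)c(OC)c3)O2)C1=O | intermediate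
15 | (3E)-4-{(2S)-2-[3-methoxy-4-(triisopropylsilyloxy)phenyl]-4-oxo-3,4-dihydro-2H-pyran-6-yl}-2-(2-methylbut-3-en-2-yl)-3-(triisopropylsilyloxy)buta-1,3-dien-1-one | C=CC(C)(C)C(=C=O)/C(O[Si](C(C)C)(C(C)C)C(C)C)=C\C1=CC(=O)C[C@@H](c2ccc(O[Si](C(C)C)(C(C)C)C(C)C)c(OC)c2)O1 | intermediate
16 | (2S)-2-[3-methoxy-4-(triisopropylsilyloxy)phenyl]-6-(2-methylbut-3-en-2-yl)-7-(triisopropylsilyloxy)-2,3-dihydro-4H-chromene-4,5(4aH)-dione (either configuration at C4a) | C=CC(C)(C)C1=C(O[Si](C(C)C)(C(C)C)C(C)C)C=C2O[C@H](c3ccc(O[Si](C(C)C)(C(C)C)C(C)C)c(OC)c3)CC(=O)C2C1=O | intermediate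
17 | (2S)-5-hydroxy-2-[3-methoxy-4-(triisopropylsilyloxy)phenyl]-6-(2-methylbut-3-en-2-yl)-7-(triisopropylsilyloxy)-2,3-dihydro-4H-chromen-4-one | C=CC(C)(C)c1c(O[Si](C(C)C)(C(C)C)C(C)C)cc2c(c1O)C(=O)C[C@@H](c1ccc(O[Si](C(C)C)(C(C)C)C(C)C)c(OC)c1)O2 | intermediate
18 | (2S)-5,7-dihydroxy-2-(4-hydroxy-3-methoxyphenyl)-6-(2-methylbut-3-en-2-yl)-2,3-dihydro-4H-chromen-4-one | C=CC(C)(C)c1c(O)cc2c(c1O)C(=O)C[C@@H](c1ccc(O)c(OC)c1)O2 | target

## Step count and least certain steps

Total: 8 steps. Longest linear sequence: 6 steps (steps 1, 3, 4, 5, 7, 8); steps 2 and 6 prepare the two partners.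

**Step 7 (key step).** The [2+2] must take place at an alkyne carbon carrying a quaternary centre. If it is slow, the vinylketene may be diverted into dimerisation or acylation of the product phenol. Prolonged 254 nm irradiation of the flavanone chromophore could also open the O1–C2 bond photochemically and erode the configuration.
Fallback (thermal ketene generation, no light), setting out from 9: a Wolff rearrangement catalysed by AgOCOPh in aqueous THF gives the homologous acid {(2S)-2-[3-methoxy-4-(triisopropylsilyloxy)phenyl]-4-oxo-3,4-dihydro-2H-pyran-6-yl}acetic acid F1. 1-Chloro-N,N,2-trimethylprop-1-en-1-amine converts it into the acid chloride {(2S)-2-[3-methoxy-4-(triisopropylsilyloxy)phenyl]-4-oxo-3,4-dihydro-2H-pyran-6-yl}acetyl chloride F2. Slow addition of F2 to Et3N and a large excess of 12 in toluene at 80–110 °C dehydrochlorinates it to vinylketene 13, where the route is rejoined and continues through 14, 15 and 16 to 17. Ketene generation from acid chlorides in the presence of siloxyalkynes is known chemistry for resorcinol synthesis.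

**Step 3.** The ester group makes diene 4 a weaker nucleophile than the dienes of the known cases, and aldehyde 2 is electron-rich, so low conversion or poor facial selectivity is possible. Partial ionisation of the C2–O1 bond during the acid cyclisation would also lower the enantiomeric purity.
Fallback (reagent-controlled allylation, then ring construction), setting out from 2: Brown allylation with (–)-B-allyldiisopinocampheylborane should give (1S)-1-[3-methoxy-4-(triisopropylsilyloxy)phenyl]but-3-en-1-ol F3. Wacker oxidation (PdCl2, CuCl, O2, DMF/H2O) gives (4S)-4-hydroxy-4-[3-methoxy-4-(triisopropylsilyloxy)phenyl]butan-2-one F4. Its dianion (LDA, 2.2 equiv, THF, –78 °C) is acylated at the methyl group with dimethyl oxalate to give methyl (6S)-6-hydroxy-6-[3-methoxy-4-(triisopropylsilyloxy)phenyl]-2,4-dioxohexanoate F5. Catalytic TFA cyclodehydrates F5 to 6, where the route is rejoined.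

**Step 5.** Diazomethane may add as a 1,3-dipole to the C4a=C8a bond of 8 or 9 (pyrazoline formation) in competition with C-acylation.
Fallback (diazo transfer in place of diazoalkane acylation), setting out from 8: Pd(PPh3)4-catalysed coupling with Me2Zn gives the methyl ketone (2S)-6-acetyl-2-[3-methoxy-4-(triisopropylsilyloxy)phenyl]-2,3-dihydro-4H-pyran-4-one F6. Kinetic enolisation with LiHMDS at –78 °C and trifluoroacetylation with CF3CO2CH2CF3 gives 4,4,4-trifluoro-1-{(2S)-2-[3-methoxy-4-(triisopropylsilyloxy)phenyl]-4-oxo-3,4-dihydro-2H-pyran-6-yl}butane-1,3-dione F7. Detrifluoroacetylative diazo transfer (MsN3, Et3N, H2O, MeCN) converts F7 into 9, where the route is rejoined.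

**Step 6.** Addition of LiCHBr2 to the neopentyl-type ester carbonyl may be sluggish, the rearrangement to the ynolate incomplete, or silylation may occur on carbon to give a silylketene. The volatile, moisture-sensitive siloxyalkyne may also be lost on isolation.
Fallback (ynolate by acetylide oxidation), setting out from 10: DIBAL-H reduction at –78 °C gives 2,2-dimethylbut-3-enal F8. Ohira–Bestmann homologation (dimethyl (1-diazo-2-oxopropyl)phosphonate, K2CO3, MeOH) gives 3,3-dimethylpent-1-en-4-yne F9, handled in solution. Deprotonation with n-BuLi and oxidation of the lithium acetylide with LiOOt-Bu gives ynolate 11, where the route is rejoined before silylation to 12.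

## Further compounds

F1 | step 7 | {(2S)-2-[3-methoxy-4-(triisopropylsilyloxy)phenyl]-4-oxo-3,4-dihydro-2H-pyran-6-yl}acetic acid | OC(=O)CC1=CC(=O)C[C@@H](c2ccc(O[Si](C(C)C)(C(C)C)C(C)C)c(OC)c2)O1
F2 | step 7 | {(2S)-2-[3-methoxy-4-(triisopropylsilyloxy)phenyl]-4-oxo-3,4-dihydro-2H-pyran-6-yl}acetyl chloride | ClC(=O)CC1=CC(=O)C[C@@H](c2ccc(O[Si](C(C)C)(C(C)C)C(C)C)c(OC)c2)O1
F3 | step 3 | (1S)-1-[3-methoxy-4-(triisopropylsilyloxy)phenyl]but-3-en-1-ol | C=CC[C@H](O)c1ccc(O[Si](C(C)C)(C(C)C)C(C)C)c(OC)c1
F4 | step 3 | (4S)-4-hydroxy-4-[3-methoxy-4-(triisopropylsilyloxy)phenyl]butan-2-one | CC(=O)C[C@H](O)c1ccc(O[Si](C(C)C)(C(C)C)C(C)C)c(OC)c1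
F5 | step 3 | methyl (6S)-6-hydroxy-6-[3-methoxy-4-(triisopropylsilyloxy)phenyl]-2,4-dioxohexanoate | COC(=O)C(=O)CC(=O)C[C@H](O)c1ccc(O[Si](C(C)C)(C(C)C)C(C)C)c(OC)c1
F6 | step 5 | (2S)-6-acetyl-2-[3-methoxy-4-(triisopropylsilyloxy)phenyl]-2,3-dihydro-4H-pyran-4-one | CC(=O)C1=CC(=O)C[C@@H](c2ccc(O[Si](C(C)C)(C(C)C)C(C)C)c(OC)c2)O1
F7 | step 5 | 4,4,4-trifluoro-1-{(2S)-2-[3-methoxy-4-(triisopropylsilyloxy)phenyl]-4-oxo-3,4-dihydro-2H-pyran-6-yl}butane-1,3-dione | FC(F)(F)C(=O)CC(=O)C1=CC(=O)C[C@@H](c2ccc(O[Si](C(C)C)(C(C)C)C(C)C)c(OC)c2)O1
F8 | step 6 | 2,2-dimethylbut-3-enal | C=CC(C)(C)C=O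
F9 | step 6 | 3,3-dimethylpent-1-en-4-yne | C=CC(C)(C)C#C
A1 | alternative 1 | tert-butyl 2-acetyl-3-(methoxymethoxy)-5-(triisopropylsilyloxy)phenyl carbonate | CC(=O)c1c(OC(=O)OC(C)(C)C)cc(O[Si](C(C)C)(C(C)C)C(C)C)cc1OCOC
A2 | alternative 1 | 3-(methoxymethoxy)-2-(2-methylbut-3-en-2-yl)-5-(triisopropylsilyloxy)phenol | C=CC(C)(C)c1c(O)cc(O[Si](C(C)C)(C(C)C)C(C)C)cc1OCOC
A3 | alternative 2 | 3,5-bis(methoxymethoxy)-4-(2-methylbut-3-en-2-yl)-2-(trimethylsilyl)phenyl trifluoromethanesulfonate | C=CC(C)(C)c1c(OCOC)cc(OS(=O)(=O)C(F)(F)F)c([Si](C)(C)C)c1OCOC
A4 | alternative 2 | methyl (3S)-3-hydroxy-3-[3-methoxy-4-(methoxymethoxy)phenyl]propanoate | COC(=O)C[C@H](O)c1ccc(OCOC)c(OC)c1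
A5 | alternative 2 | (2S)-5,7-bis(methoxymethoxy)-2-[3-methoxy-4-(methoxymethoxy)phenyl]-6-(2-methylbut-3-en-2-yl)-2,3-dihydro-4H-chromen-4-one | C=CC(C)(C)c1c(OCOC)cc2c(c1OCOC)C(=O)C[C@@H](c1ccc(OCOC)c(OC)c1)O2
A6 | alternative 3 | (2S)-2-[3-methoxy-4-(methoxymethoxy)phenyl]-6-(methylsulfanyl)-2,3-dihydro-4H-pyran-4-one | CSC1=CC(=O)C[C@@H](c2ccc(OCOC)c(OC)c2)O1
A7 | alternative 3 | methyl 2-(2-methylbut-3-en-2-yl)-3-oxobutanoate | COC(=O)C(C(C)=O)C(C)(C)C=C
A8 | alternative 3 | (2S)-5,7-dihydroxy-2-[3-methoxy-4-(methoxymethoxy)phenyl]-6-(2-methylbut-3-en-2-yl)-2,3-dihydro-4H-chromen-4-one | C=CC(C)(C)c1c(O)cc2c(c1O)C(=O)C[C@@H](c1ccc(OCOC)c(OC)c1)O2
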